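**Assumption:** the oxane ring is taken to arise in nature by oxidation of the electron-rich aryl ring of a linear (3S,5S)-1,7-diarylheptane-3,5-diol to a p-quinone methide that the C5 hydroxyl captures; 3,4-dihydroxy-5-methoxybenzaldehyde (5-hydroxyvanillin) is bought as a catalogue compound.

## Retrosynthetic overview

1. The target is the all-cis, all-equatorial (2S,4R,6S)-2,4,6-trisubstituted oxane. Its benzylic C2–O bond is opened oxidatively to the linear (3S,5S)-1,7-diarylheptane-3,5-diol; forward, catechol → o-quinone → p-quinone methide, captured by the C5–OH (sets C2).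
2. The anti-diol comes from the 1,7-diarylheptane-3,5-dione by one double asymmetric hydrogenation, which sets both carbinol centres (C4 and C6 of the oxane).
3. The saturated diketone comes from the unsymmetrical curcuminoid (C=C hydrogenation), itself from acetylacetone + 4-hydroxybenzaldehyde + 5-hydroxyvanillin in a one-pot boron-templated double aldol condensation.
4. Ring order: only the oxane ring, formed in the last step; no protecting groups.

## Route

**Step 1**
Reactants: 1 acetylacetone; 2 4-hydroxybenzaldehyde; 3 3,4-dihydroxy-5-methoxybenzaldehyde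
Product: 7 (1E,6E)-1-(3,4-dihydroxy-5-methoxyphenyl)-7-(4-hydroxyphenyl)hepta-1,6-diene-3,5-dione, via acetylacetone boron chelate 4 (not isolated), via mono-styryl boron chelate 5 (not isolated), via curcuminoid boron chelate 6 (not isolated)
Conditions: 1 (1.0 equiv), B2O3 (0.7 equiv), EtOAc, 70 °C, 30 min; 2 (1.4 equiv), B(OBu)3 (4 equiv), n-BuNH2 (0.2 equiv, slow), 70 °C, 2 h; then 3 (0.4 equiv, limiting), n-BuNH2 (0.1 equiv), 70 °C, 4 h; 0.5 M aq HCl, 60 °C, 1 h; chromatography
Reagents that add atoms: none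
Why: Pabon-type boron-templated double aldol (Knoevenagel) condensation, in which boron chelation blocks the central CH2 and directs amine-catalysed condensation to the two terminal methyl groups; feeding cheap 2 first and the valuable 3 last as limiting aldehyde channels 3 mainly into the unsymmetrical product (the less polar symmetrical bis(4-hydroxyphenyl) curcuminoid is removed on silica), both alkenes form E under thermodynamic control, and no stereocentre is created.

**Step 2**
Reactants: 7 (1E,6E)-1-(3,4-dihydroxy-5-methoxyphenyl)-7-(4-hydroxyphenyl)hepta-1,6-diene-3,5-dione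
Product: 8 1-(3,4-dihydroxy-5-methoxyphenyl)-7-(4-hydroxyphenyl)heptane-3,5-dione
Conditions: H2 (1 atm), 10% Pd/C (5 mol% Pd), EtOAc–MeOH (4:1), rt, stopped at 2 equiv H2
Reagents that add atoms: none
Why: chemoselective heterogeneous hydrogenation of the two conjugated C=C bonds (the curcumin → tetrahydrocurcumin reaction), which leaves the enolised 1,3-diketone and the free phenols untouched; no stereocentre is created.

**Step 3**
Reactants: 8 1-(3,4-dihydroxy-5-methoxyphenyl)-7-(4-hydroxyphenyl)heptane-3,5-dione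
Product: 11 (3S,5S)-1-(3,4-dihydroxy-5-methoxyphenyl)-7-(4-hydroxyphenyl)heptane-3,5-diol, via hydroxy ketone 9 (not isolated), via regioisomeric hydroxy ketone 10 (not isolated)
Conditions: RuCl2[(S)-BINAP] (1 mol%), H2 (70 atm), degassed MeOH, 50 °C, 40 h
Reagents that add atoms: none
Why: Noyori asymmetric hydrogenation of a 1,3-diketone, in which the chelated β-dicarbonyl is reduced under catalyst control first to the (S)-hydroxy ketones 9 and 10 and then, again catalyst-controlled, to the anti-(3S,5S)-diol (the same sense as (S)-BINAP giving (S,S)-pentane-2,4-diol from acetylacetone), so both carbinol centres (future C4 and C6) are set at once and the minor antipode is diverted into the separable syn diol.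

**Step 4**
Reactants: 11 (3S,5S)-1-(3,4-dihydroxy-5-methoxyphenyl)-7-(4-hydroxyphenyl)heptane-3,5-diol
Product: 14 5-[(2S,4R,6S)-4-hydroxy-6-[2-(4-hydroxyphenyl)ethyl]oxan-2-yl]-3-methoxybenzene-1,2-diol (CNP0186008.1), via ortho-quinone 12 (not isolated), via para-quinone methide 13 (not isolated)
Conditions: DDQ (1.0 equiv, added over 1 h), 1,4-dioxane (0.01 M), 10 °C to rt, Ar
Reagents that add atoms: none
Why: Proposed new method: DDQ oxidises the pyrogallol-type ring (far more electron-rich than the 4-hydroxyphenyl ring) to ortho-quinone 12, whose vinylogous enolisation (catalysed by the acidic DDQH2 formed) gives para-quinone methide 13; only the C5 hydroxyl can reach the exocyclic carbon through a six-membered chair (the C3 hydroxyl would give an oxetane), and this 1,6-addition re-aromatises the catechol; with the CH2CH2Ar and OH groups equatorial the aryl group also ends equatorial (favoured both in the chair transition state and thermodynamically, through reversible quinone-methide formation), which sets C2 as S; the closest known reaction types are carnosic acid → carnosol (catechol → ortho-quinone → quinone methide → intramolecular O-capture) and DDQ oxidative cyclisations of 4-hydroxyaryl alkanols (dibenzylbutanediol lignans to 2-aryltetrahydrofurans, 1,3-diarylpropanes to flavans).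

## Compound list

1 | acetylacetone (pentane-2,4-dione) | CC(=O)CC(C)=O | starting material
2 | 4-hydroxybenzaldehyde | O=Cc1ccc(O)cc1 | starting material
3 | 3,4-dihydroxy-5-methoxybenzaldehyde (5-hydroxyvanillin) | COc1cc(C=O)cc(O)c1O | starting material
4 | acetylacetone boron chelate (drawn as the dibutoxyboron chelate, 2,2-dibutoxy-4,6-dimethyl-1,3,2-dioxaborinine zwitterion) | CC1=CC(C)=[O+][B-](OCCCC)(OCCCC)O1 | intermediate
5 | mono-styryl boron chelate (dibutoxyboron chelate of (5E)-6-(4-hydroxyphenyl)hex-5-ene-2,4-dione) | CC1=CC(/C=C/c2ccc(O)cc2)=[O+][B-](OCCCC)(OCCCC)O1 | intermediate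
6 | curcuminoid boron chelate (dibutoxyboron chelate of 7) | COc1cc(/C=C/C2=CC(/C=C/c3ccc(O)cc3)=[O+][B-](OCCCC)(OCCCC)O2)cc(O)c1O | intermediate
7 | (1E,6E)-1-(3,4-dihydroxy-5-methoxyphenyl)-7-(4-hydroxyphenyl)hepta-1,6-diene-3,5-dione (drawn as diketo tautomer) | COc1cc(/C=C/C(=O)CC(=O)/C=C/c2ccc(O)cc2)cc(O)c1O | intermediate
8 | 1-(3,4-dihydroxy-5-methoxyphenyl)-7-(4-hydroxyphenyl)heptane-3,5-dione | COc1cc(CCC(=O)CC(=O)CCc2ccc(O)cc2)cc(O)c1O | intermediate
9 | (5S)-1-(3,4-dihydroxy-5-methoxyphenyl)-5-hydroxy-7-(4-hydroxyphenyl)heptan-3-one | COc1cc(CCC(=O)C[C@@H](O)CCc2ccc(O)cc2)cc(O)c1O | intermediate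
10 | (5S)-7-(3,4-dihydroxy-5-methoxyphenyl)-5-hydroxy-1-(4-hydroxyphenyl)heptan-3-one | COc1cc(CC[C@H](O)CC(=O)CCc2ccc(O)cc2)cc(O)c1O | intermediate
11 | (3S,5S)-1-(3,4-dihydroxy-5-methoxyphenyl)-7-(4-hydroxyphenyl)heptane-3,5-diol (anti diol) | COc1cc(CC[C@H](O)C[C@@H](O)CCc2ccc(O)cc2)cc(O)c1O | intermediate
12 | 5-[(3S,5S)-3,5-dihydroxy-7-(4-hydroxyphenyl)heptyl]-3-methoxycyclohexa-3,5-diene-1,2-dione (ortho-quinone) | COC1=CC(CC[C@H](O)C[C@@H](O)CCc2ccc(O)cc2)=CC(=O)C1=O | intermediate
13 | 4-[(3S,5S)-3,5-dihydroxy-7-(4-hydroxyphenyl)heptylidene]-2-hydroxy-6-methoxycyclohexa-2,5-dien-1-one (para-quinone methide; exocyclic alkene geometry not defined) | COC1=CC(=CC[C@H](O)C[C@@H](O)CCc2ccc(O)cc2)C=C(O)C1=O | intermediate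
14 | 5-[(2S,4R,6S)-4-hydroxy-6-[2-(4-hydroxyphenyl)ethyl]oxan-2-yl]-3-methoxybenzene-1,2-diol (all-cis) | COc1cc([C@@H]2C[C@H](O)C[C@H](CCc3ccc(O)cc3)O2)cc(O)c1O | target

## Step count and risk

Total steps: 4. Longest linear sequence: 4 (from 1, 2 or 3).

Ranked by risk: step 4 > step 1 > step 3. The fallbacks are given in route order because the later ones reuse compounds of the first.

**Step 1.** The risk is statistical loss to the two symmetrical curcuminoids and sequestration of boron by the free catechol of 3. The fallback is non-statistical and masks the catechol; it sets out from 3 and comes back at 8.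
- 3 is benzylated (BnBr, K2CO3, DMF) to 3,4-bis(benzyloxy)-5-methoxybenzaldehyde F1.
- Separately, commercial 4-(4-hydroxyphenyl)butan-2-one is acylated at its methyl group (EtOAc, NaH 3 equiv, THF; Claisen condensation) to 6-(4-hydroxyphenyl)hexane-2,4-dione F2.
- The same boron-templated condensation (B2O3, B(OBu)3, n-BuNH2, EtOAc; aq HCl), in which only the terminal CH3 of F2 reacts, joins F1 and F2 to (1E)-1-[3,4-bis(benzyloxy)-5-methoxyphenyl]-7-(4-hydroxyphenyl)hept-1-ene-3,5-dione F3.
- H2 over 10% Pd/C saturates the alkene and cleaves both benzyl ethers in one operation to give 8.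

**Step 3.** The risk is that the free catechol binds ruthenium and stalls the hydrogenation or erodes the anti:syn ratio. The fallback reduces a phenol-masked substrate; it sets out from 8 and comes back at 11.
- 8 is acylated on its three phenols (PivCl 3.3 equiv, pyridine, 0 °C) to 5-{7-[4-(pivaloyloxy)phenyl]-3,5-dioxoheptyl}-3-methoxy-1,2-phenylene bis(2,2-dimethylpropanoate) F4.
- Hydrogenation with RuCl2[(S)-BINAP] as in step 3 gives 5-{(3S,5S)-3,5-dihydroxy-7-[4-(pivaloyloxy)phenyl]heptyl}-3-methoxy-1,2-phenylene bis(2,2-dimethylpropanoate) F5.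
- Methanolysis (NaOMe, MeOH, Ar; then AcOH) returns 11.

**Step 4.** The risks are ring attack of the C3 hydroxyl on ortho-quinone 12 (chroman formation), quinone oligomerisation, and over-oxidation of the product catechol. The fallback closes the ring by a conventional oxa-Michael addition at the ketone oxidation level instead of oxidatively; it sets out from 3 and comes back at 14.
- 3 is taken through 3,4-bis(benzyloxy)-5-methoxybenzaldehyde F1 and, with 6-(4-hydroxyphenyl)hexane-2,4-dione F2, to (1E)-1-[3,4-bis(benzyloxy)-5-methoxyphenyl]-7-(4-hydroxyphenyl)hept-1-ene-3,5-dione F3, exactly as in the step 1 fallback.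
- Partial hydrogenation with RuCl2[(S)-BINAP] (H2 4 atm, MeOH–CH2Cl2, 30 °C, stopped after 1 equiv) reduces the non-conjugated C5 carbonyl in preference to the styryl ketone, as with 1-phenylbutane-1,3-dione. It gives (1E,5S)-1-[3,4-bis(benzyloxy)-5-methoxyphenyl]-5-hydroxy-7-(4-hydroxyphenyl)hept-1-en-3-one F6.
- Catalytic camphorsulfonic acid in CH2Cl2 closes F6 by reversible 6-endo oxa-Michael addition to the thermodynamic cis ketone (2S,6S)-2-[3,4-bis(benzyloxy)-5-methoxyphenyl]-6-[2-(4-hydroxyphenyl)ethyl]oxan-4-one F7.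
- NaBH4 in MeOH at −40 °C attacks axially to give the equatorial alcohol (2S,4R,6S)-2-[3,4-bis(benzyloxy)-5-methoxyphenyl]-6-[2-(4-hydroxyphenyl)ethyl]oxan-4-ol F8.
- H2 over 10% Pd/C in EtOAc removes both benzyl groups to give 14.

## Further compounds

F1 | step 1 | 3,4-bis(benzyloxy)-5-methoxybenzaldehyde | COc1cc(C=O)cc(OCc2ccccc2)c1OCc1ccccc1
F2 | step 1 | 6-(4-hydroxyphenyl)hexane-2,4-dione | CC(=O)CC(=O)CCc1ccc(O)cc1
F3 | step 1 | (1E)-1-[3,4-bis(benzyloxy)-5-methoxyphenyl]-7-(4-hydroxyphenyl)hept-1-ene-3,5-dione | COc1cc(/C=C/C(=O)CC(=O)CCc2ccc(O)cc2)cc(OCc2ccccc2)c1OCc1ccccc1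
F4 | step 3 | 5-{7-[4-(pivaloyloxy)phenyl]-3,5-dioxoheptyl}-3-methoxy-1,2-phenylene bis(2,2-dimethylpropanoate) | COc1cc(CCC(=O)CC(=O)CCc2ccc(OC(=O)C(C)(C)C)cc2)cc(OC(=O)C(C)(C)C)c1OC(=O)C(C)(C)C
F5 | step 3 | 5-{(3S,5S)-3,5-dihydroxy-7-[4-(pivaloyloxy)phenyl]heptyl}-3-methoxy-1,2-phenylene bis(2,2-dimethylpropanoate) | COc1cc(CC[C@H](O)C[C@@H](O)CCc2ccc(OC(=O)C(C)(C)C)cc2)cc(OC(=O)C(C)(C)C)c1OC(=O)C(C)(C)C
F6 | step 4 | (1E,5S)-1-[3,4-bis(benzyloxy)-5-methoxyphenyl]-5-hydroxy-7-(4-hydroxyphenyl)hept-1-en-3-one | COc1cc(/C=C/C(=O)C[C@@H](O)CCc2ccc(O)cc2)cc(OCc2ccccc2)c1OCc1ccccc1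
F7 | step 4 | (2S,6S)-2-[3,4-bis(benzyloxy)-5-methoxyphenyl]-6-[2-(4-hydroxyphenyl)ethyl]oxan-4-one | COc1cc([C@@H]2CC(=O)C[C@H](CCc3ccc(O)cc3)O2)cc(OCc2ccccc2)c1OCc1ccccc1
F8 | step 4 | (2S,4R,6S)-2-[3,4-bis(benzyloxy)-5-methoxyphenyl]-6-[2-(4-hydroxyphenyl)ethyl]oxan-4-ol | COc1cc([C@@H]2C[C@H](O)C[C@H](CCc3ccc(O)cc3)O2)cc(OCc2ccccc2)c1OCc1ccccc1
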